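Cuts: the styryl bond C6–Cα (Heck), the inter-unit bond C3–C6′, and the bond C3′–C1″ to resorcinol ring C (two nickel-catalysed decarboxylative arylations). What remains is one dihydrobenzofuran-3-carboxylate, needed twice.
Enabling feature: each dihydrobenzofuran (ring system 1: O1, C2, C3, C3a–C7a; ring system 2: the same atoms primed) has a 4-hydroxyphenyl group on an S-configured C2, oxygen at C4 and a carbon substituent at C6. These are the C2 aryl group, O1 and the 5,7-dioxygenated benzo ring of (2S)-naringenin, with the pyranone one atom smaller.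
Ring order: all six-membered rings are bought. The only ring-forming event is the oxidative contraction pyranone → dihydrofuran (C3–C3a made, old C4 pushed out as the C3 ester), run once on a 7-OTf/4′-OMs/5-OMe flavanone.
Chain order: ester → redox-active ester. Coupling with ring C completes ring system 2. Its triflate becomes an iodide and takes a second portion of the same redox-active ester (C3–C6′). The surviving C6 triflate is styrylated, then demethylation and demesylation finish the route.
Stereochemistry: C2 and C2′ are the untouched C2 of naringenin. C3 and C3′ follow by 1,2-induction: trans in the ring contraction and, once decarboxylation has flattened them, trans again when arylnickel captures the radical anti to the C2 aryl group. The E alkene comes from the Heck step.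

Key step: step 4

Assumption: (2S)-naringenin is bought as the single enantiomer; because commercial lots differ in optical purity and flavanones racemise through the chalcone in base, the ee of 1 and again of 4 is to be checked by chiral HPLC, and no step before the ring contraction uses a base stronger than a tertiary amine.

Step 1
Reactants: 1 (2S)-naringenin
Product: 2 (2S)-7-O-triflylnaringenin
Conditions: PhNTf2 (1.0 equiv), iPr2NEt (1.05 equiv), THF–DMF, 0 °C
Reagents that add atoms: N-phenylbis(trifluoromethanesulfonimide), O=S(=O)(N(c1ccccc1)S(=O)(=O)C(F)(F)F)C(F)(F)F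
Why: Chemoselective O-triflation: the 7-OH, para to the acyl carbon and hence a vinylogous acid, is the most acidic phenol and the 5-OH is locked in a hydrogen bond to the carbonyl oxygen, so one equivalent of a hindered amine ionises only O7 and the mild triflyl donor reacts only with that phenoxide, while base strength and temperature stay too low for chalcone opening at C2.

Step 2
Reactants: 2 (2S)-7-O-triflylnaringenin
Product: 3 (2S)-4′-O-mesyl-7-O-triflylnaringenin
Conditions: MsCl (1.05 equiv), pyridine, CH2Cl2, 0 °C
Reagents that add atoms: methanesulfonyl chloride, CS(=O)(=O)Cl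
Why: O-Sulfonylation of the only unchelated phenol left, with the selectivity of the familiar 7,4′-diacylation of naringenin in pyridine that spares the hydrogen-bonded 5-OH; pyridine is too weak a base to enolise C3, so C2 is safe.

Step 3
Reactants: 3 (2S)-4′-O-mesyl-7-O-triflylnaringenin
Product: 4 (2S)-5-O-methyl-4′-O-mesyl-7-O-triflylnaringenin
Conditions: MeOH (3 equiv), PPh3, DIAD, THF, 0 °C → rt
Reagents that add atoms: methanol, CO
Why: Mitsunobu etherification, known to alkylate the chelated 5-OH of 7,4′-di-O-acylated naringenin, needs no added base: the phenol, made more acidic by the meta triflate, protonates the betaine and its phenoxide attacks the methyl group of the methoxyphosphonium ion, so the retro-oxa-Michael route to the chalcone that carbonate and methyl iodide would open is avoided and C2 stays S.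

Step 4
Reactants: 4 (2S)-5-O-methyl-4′-O-mesyl-7-O-triflylnaringenin
Product: 7 methyl (2S,3S)-4-methoxy-2-(4-mesyloxyphenyl)-6-triflyloxy-2,3-dihydrobenzofuran-3-carboxylate, via methyl enol ether 5 (not isolated), via trans-3-iodanyl dimethyl ketal 6 (not isolated)
Conditions: PhI(OAc)2 (1.2 equiv), conc. H2SO4 (cat.), HC(OMe)3, rt
Reagents that add atoms: trimethyl orthoformate, COC(OC)OC
Why: Acid and orthoformate turn ketone 4 into enol ether 5, the trivalent iodine electrophile adds to C3 of 5 on the face anti to the equatorial C2 aryl group, and methanol caps the oxocarbenium ion to give ketal 6, whose equatorial C3–I bond lies antiperiplanar to C4–C4a. C4a then shifts from C4 to C3 with inversion as iodobenzene leaves, and the exocyclic dimethoxycarbenium ion hands one methyl group to acetate and remains as the methyl ester. This is the known oxidative ring contraction of flavanones to methyl trans-2-aryl-2,3-dihydrobenzofuran-3-carboxylates with PhI(OAc)2 or Tl(NO3)3 in trimethyl orthoformate, a relative of the oxidative 1,2-aryl shift of alkyl aryl ketones to arylalkanoates. The ring O1–C2–C3–C3a–C7a arises by contraction of the pyranone through this 1,2-shift (C3–C3a made while C4–C4a breaks), not by cyclisation of an open chain. The new stereocentre C3 is governed by C2: anti attack of iodine followed by the invertive shift places the ester trans to the aryl group (2S,3S), which is also the more stable epimer, and no bond to C2 is touched. The step needs migration of C4a rather than of the C2 aryl group (isoflavone) or loss of the C2 hydrogen (flavone); C4a keeps two ortho oxygen donors (5-OMe, O1) that outweigh the para triflate, the C2 aryl group is deactivated by its mesylate, and both sulfonates shield the rings from iodination and oxidation.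

Step 5
Reactants: 7 methyl (2S,3S)-4-methoxy-2-(4-mesyloxyphenyl)-6-triflyloxy-2,3-dihydrobenzofuran-3-carboxylate
Product: 8 (2S,3S)-4-methoxy-2-(4-mesyloxyphenyl)-6-triflyloxy-2,3-dihydrobenzofuran-3-carboxylic acid
Conditions: 6 M aq HCl, 1,4-dioxane, 90 °C
Reagents that add atoms: water, O
Why: Acid-catalysed ester hydrolysis: aryl triflate, aryl mesylate and aryl methyl ether are all stable to hot aqueous acid, the mesylate-deactivated C2 position does not ionise, saponification is avoided because a C3 carbanion could expel O1 and erase C2, and any enolisation at C3 only returns the more stable trans acid.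

Step 6
Reactants: 8 (2S,3S)-4-methoxy-2-(4-mesyloxyphenyl)-6-triflyloxy-2,3-dihydrobenzofuran-3-carboxylic acid
Product: 9 1,3-dioxoisoindolin-2-yl (2S,3S)-4-methoxy-2-(4-mesyloxyphenyl)-6-triflyloxy-2,3-dihydrobenzofuran-3-carboxylate (redox-active ester)
Conditions: N-hydroxyphthalimide, DIC, DMAP (5 mol %), CH2Cl2, 0 °C → rt
Reagents that add atoms: N-hydroxyphthalimide, O=C1c2ccccc2C(=O)N1O
Why: Carbodiimide (Steglich-type) esterification gives the redox-active ester under nearly neutral conditions, with only catalytic DMAP and low temperature so that the now more acidic C3–H is not removed.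

Step 7
Reactants: 9 redox-active ester; 10 1-iodo-3,5-dimethoxybenzene (1.3 equiv)
Product: 11 (2S,3S)-3-(3,5-dimethoxyphenyl)-4-methoxy-2-(4-mesyloxyphenyl)-2,3-dihydrobenzofuran-6-yl triflate
Conditions: NiBr2(dme) (10 mol %), 4,4′-di-tert-butyl-2,2′-bipyridine (10 mol %), Zn (2 equiv), DMA, rt
Reagents that add atoms: none
Why: Nickel-catalysed reductive decarboxylative cross-electrophile arylation of an N-hydroxyphthalimide ester with an aryl iodide: bipyridine-ligated zerovalent nickel inserts into C–I far faster than into aryl triflate or mesylate (both known spectators under such conditions), single-electron reduction of 9 releases CO2 and the planar benzylic C3 radical, whose C2–O1 bond lies in the nodal plane and so does not fragment, and the arylnickel species captures it on the face anti to the C2 aryl group so that reductive elimination sets C3 trans (3S).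

Step 8
Reactants: 11 (2S,3S)-3-(3,5-dimethoxyphenyl)-4-methoxy-2-(4-mesyloxyphenyl)-2,3-dihydrobenzofuran-6-yl triflate
Product: 12 4-[(2S,3S)-3-(3,5-dimethoxyphenyl)-4-methoxy-6-trimethylstannyl-2,3-dihydrobenzofuran-2-yl]phenyl mesylate
Conditions: (Me3Sn)2 (1.5 equiv), Pd(PPh3)4 (5 mol %), LiCl (3 equiv), 1,4-dioxane, 100 °C
Reagents that add atoms: hexamethylditin, C[Sn](C)(C)[Sn](C)(C)C
Why: Palladium-catalysed stannylation of an aryl triflate with a distannane in the presence of LiCl (Stille-type transmetalation); the aryl mesylate does not add to zerovalent palladium bearing PPh3 and no stereocentre takes part.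

Step 9
Reactants: 12 4-[(2S,3S)-3-(3,5-dimethoxyphenyl)-4-methoxy-6-trimethylstannyl-2,3-dihydrobenzofuran-2-yl]phenyl mesylate
Product: 13 4-[(2S,3S)-3-(3,5-dimethoxyphenyl)-6-iodo-4-methoxy-2,3-dihydrobenzofuran-2-yl]phenyl mesylate
Conditions: I2 (1.0 equiv), CH2Cl2, 0 °C
Reagents that add atoms: iodine, II
Why: Ipso-iododestannylation: the C–Sn bond reacts with one equivalent of iodine much faster than the C–H positions of the dimethoxyphenyl ring, which puts iodine at C6, a position meta to both oxygen donors that direct iodination could not reach.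

Step 10
Reactants: 9 redox-active ester (second portion, 1.3 equiv); 13 aryl iodide
Product: 14 (2S,3S)-3-[(2S,3S)-3-(3,5-dimethoxyphenyl)-4-methoxy-2-(4-mesyloxyphenyl)-2,3-dihydrobenzofuran-6-yl]-4-methoxy-2-(4-mesyloxyphenyl)-2,3-dihydrobenzofuran-6-yl triflate
Conditions: NiBr2(dme) (15 mol %), 4,4′-di-tert-butyl-2,2′-bipyridine (15 mol %), Zn (2 equiv), DMA, rt
Reagents that add atoms: none
Why: The same nickel-catalysed decarboxylative cross-electrophile arylation as in step 7, now as fragment union: the unhindered C6′–I bond of 13 is the only bond that adds to nickel, the C6 triflate of 9 is kept for the next step, and the C3 radical is again captured anti to its own C2 aryl group, which sets C3 trans (3S) independently of the remote stereocentres of 13.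

Step 11
Reactants: 14 bis(dihydrobenzofuran) triflate; 15 4-methoxystyrene (2 equiv)
Product: 16 the 6-[(E)-4-methoxystyryl] analogue of 14 (pentamethyl ether bis-mesylate of the target)
Conditions: PdCl2(PPh3)2 (5 mol %), LiCl (3 equiv), Et3N (3 equiv), DMF, 100 °C
Reagents that add atoms: none
Why: Mizoroki–Heck reaction of the aryl triflate; chloride steers it through the neutral arylpalladium chloride pathway so that the styrene is arylated at its terminal carbon, syn insertion followed by syn β-hydride elimination gives the E alkene, and the mesylates stay inert.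

Step 12
Reactants: 16 pentamethyl ether bis-mesylate
Product: 17 4′,4‴-bis-O-mesylate of the target (five free phenols)
Conditions: BBr3 (15 equiv), CH2Cl2, −78 °C → rt; H2O
Reagents that add atoms: none
Why: Boron tribromide cleavage of aryl methyl ethers, routine for methylated stilbenoids; the two mesylates survive and keep the C2 and C2′ aryl groups electron-poor, so the benzylic C2–O1 and C2′–O1′ bonds are not ionised by the Lewis acid and the four stereocentres stay as set.

Step 13
Reactants: 17 bis-mesylate of the target
Product: 18 CNP0248228.2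
Conditions: KOH (2 M aq), MeOH, Ar, 50 °C; then 1 M HCl
Reagents that add atoms: none
Why: Alkaline hydrolysis of aryl methanesulfonates (S–O cleavage, directly or through the sulfene) under argon frees the last two phenols; the ring oxygens sit on rings that already carry a phenoxide and are poor leaving groups, so quinone methide opening at C2 is not expected at this temperature.

Compound list
1 | (2S)-naringenin | O=C1C[C@@H](c2ccc(O)cc2)Oc2cc(O)cc(O)c12 | starting material
2 | (2S)-7-O-triflylnaringenin | O=C1C[C@@H](c2ccc(O)cc2)Oc2cc(OS(=O)(=O)C(F)(F)F)cc(O)c12 | intermediate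
3 | (2S)-4′-O-mesyl-7-O-triflylnaringenin | O=C1C[C@@H](c2ccc(OS(C)(=O)=O)cc2)Oc2cc(OS(=O)(=O)C(F)(F)F)cc(O)c12 | intermediate
4 | (2S)-5-O-methyl-4′-O-mesyl-7-O-triflylnaringenin | O=C1C[C@@H](c2ccc(OS(C)(=O)=O)cc2)Oc2cc(OS(=O)(=O)C(F)(F)F)cc(OC)c12 | intermediate
5 | (2S)-4,5-dimethoxy-2-(4-mesyloxyphenyl)-2H-chromen-7-yl triflate (methyl enol ether of 4) | COC1=C[C@@H](c2ccc(OS(C)(=O)=O)cc2)Oc2cc(OS(=O)(=O)C(F)(F)F)cc(OC)c12 | intermediate
6 | (2R,3R)-3-[acetoxy(phenyl)-λ3-iodanyl]-4,4,5-trimethoxy-2-(4-mesyloxyphenyl)chroman-7-yl triflate (2,3-trans; C2 unchanged in space, descriptor changed by priority) | COC1(OC)[C@H](I(OC(C)=O)c3ccccc3)[C@@H](c2ccc(OS(C)(=O)=O)cc2)Oc2cc(OS(=O)(=O)C(F)(F)F)cc(OC)c12 | intermediate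
7 | methyl (2S,3S)-4-methoxy-2-(4-mesyloxyphenyl)-6-triflyloxy-2,3-dihydrobenzofuran-3-carboxylate (trans) | FC(F)(F)S(=O)(=O)Oc1cc(OC)c2c(c1)O[C@H](c1ccc(OS(C)(=O)=O)cc1)[C@H]2C(=O)OC | intermediate
8 | (2S,3S)-4-methoxy-2-(4-mesyloxyphenyl)-6-triflyloxy-2,3-dihydrobenzofuran-3-carboxylic acid | FC(F)(F)S(=O)(=O)Oc1cc(OC)c2c(c1)O[C@H](c1ccc(OS(C)(=O)=O)cc1)[C@H]2C(=O)O | intermediate
9 | 1,3-dioxoisoindolin-2-yl ester of 8 (redox-active ester) | FC(F)(F)S(=O)(=O)Oc1cc(OC)c2c(c1)O[C@H](c1ccc(OS(C)(=O)=O)cc1)[C@H]2C(=O)ON1C(=O)c2ccccc2C1=O | intermediate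
10 | 1-iodo-3,5-dimethoxybenzene | COc1cc(I)cc(OC)c1 | starting material
11 | (2S,3S)-3-(3,5-dimethoxyphenyl)-4-methoxy-2-(4-mesyloxyphenyl)-2,3-dihydrobenzofuran-6-yl triflate | FC(F)(F)S(=O)(=O)Oc1cc(OC)c2c(c1)O[C@H](c1ccc(OS(C)(=O)=O)cc1)[C@H]2c1cc(OC)cc(OC)c1 | intermediate
12 | 4-[(2S,3S)-3-(3,5-dimethoxyphenyl)-4-methoxy-6-trimethylstannyl-2,3-dihydrobenzofuran-2-yl]phenyl mesylate | C[Sn](C)(C)c1cc(OC)c2c(c1)O[C@H](c1ccc(OS(C)(=O)=O)cc1)[C@H]2c1cc(OC)cc(OC)c1 | intermediate
13 | 4-[(2S,3S)-3-(3,5-dimethoxyphenyl)-6-iodo-4-methoxy-2,3-dihydrobenzofuran-2-yl]phenyl mesylate | Ic1cc(OC)c2c(c1)O[C@H](c1ccc(OS(C)(=O)=O)cc1)[C@H]2c1cc(OC)cc(OC)c1 | intermediate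
14 | (2S,3S)-3-[(2S,3S)-3-(3,5-dimethoxyphenyl)-4-methoxy-2-(4-mesyloxyphenyl)-2,3-dihydrobenzofuran-6-yl]-4-methoxy-2-(4-mesyloxyphenyl)-2,3-dihydrobenzofuran-6-yl triflate | FC(F)(F)S(=O)(=O)Oc1cc(OC)c2c(c1)O[C@H](c1ccc(OS(C)(=O)=O)cc1)[C@H]2c1cc(OC)c2c(c1)O[C@H](c1ccc(OS(C)(=O)=O)cc1)[C@H]2c1cc(OC)cc(OC)c1 | intermediate
15 | 4-methoxystyrene | C=Cc1ccc(OC)cc1 | starting material
16 | pentamethyl ether bis-mesylate of the target, (2S,3S,2′S,3′S), E alkene | COc1ccc(/C=C/c2cc(OC)c3c(c2)O[C@H](c2ccc(OS(C)(=O)=O)cc2)[C@H]3c2cc(OC)c3c(c2)O[C@H](c2ccc(OS(C)(=O)=O)cc2)[C@H]3c2cc(OC)cc(OC)c2)cc1 | intermediate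
17 | bis-mesylate of the target (mesyl on the two C2/C2′ aryl oxygens, five free phenols) | Oc1ccc(/C=C/c2cc(O)c3c(c2)O[C@H](c2ccc(OS(C)(=O)=O)cc2)[C@H]3c2cc(O)c3c(c2)O[C@H](c2ccc(OS(C)(=O)=O)cc2)[C@H]3c2cc(O)cc(O)c2)cc1 | intermediate
18 | CNP0248228.2, (2S,3S)-3-[(2S,3S)-3-(3,5-dihydroxyphenyl)-4-hydroxy-2-(4-hydroxyphenyl)-2,3-dihydrobenzofuran-6-yl]-2-(4-hydroxyphenyl)-6-[(E)-4-hydroxystyryl]-2,3-dihydrobenzofuran-4-ol | Oc1ccc(/C=C/c2cc(O)c3c(c2)O[C@H](c2ccc(O)cc2)[C@H]3c2cc(O)c3c(c2)O[C@H](c2ccc(O)cc2)[C@H]3c2cc(O)cc(O)c2)cc1 | target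

Total step count: 13.
Longest linear sequence: 13 steps (1 → 18 through 11 and 13). The second portion of 9 used in step 10 comes from the same six steps.

Steps most likely to fail

Step 4. Oxidation and shift happen in one pot, and the para triflate slows the migration of C4a. The shift may therefore be outrun by loss of the C2 hydrogen (aromatisation of the hetero ring), by shift of the C2 aryl group, or by methanolysis at C3.

Step 10. Capture of the hindered benzylic radical by a bulky arylnickel partner may be slow. That would leave room for radical dimerisation, hydrogen abstraction, β-hydride loss toward the aromatic furan, or eroded facial selectivity. The fallback sets out from 9 and trades the radical capture for a two-electron transmetalation.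
- Visible-light decarboxylative borylation with bis(catecholato)diboron in DMAc should give the catechol boronic ester F1.
- F1 is transesterified in the same flask with pinacol and Et3N to the trans pinacol boronic ester F2; boron enters anti to the C2 aryl group.
- Stereoretentive Suzuki–Miyaura coupling of this secondary benzylic boronate with iodide 13 (Pd2(dba)3, PPh3, Ag2O, DME, 80 °C) leads back to 14. Zerovalent palladium takes the C–I bond ahead of the triflate.

Step 12. The electron-rich stilbene may be protonated or hydrobrominated and then oligomerise while five ethers are being cleaved. Forcing the last ether may also start to open a C2–O1 bond. The fallback sets out from 14 and demethylates before the alkene exists.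
- BBr3 should convert 14 into the tetraphenol triflate F3, since triflate and mesylates are inert to BBr3.
- Ac2O in pyridine gives the tetraacetate F4.
- Heck reaction with commercial 4-acetoxystyrene under the conditions of step 11 gives the pentaacetate bis-mesylate F5.
- One alkaline hydrolysis as in step 13 removes acetates and mesylates together and ends at 18.

Further compounds
F1 | step 10 | (2S,3S)-3-(1,3,2-benzodioxaborol-2-yl)-4-methoxy-2-(4-mesyloxyphenyl)-2,3-dihydrobenzofuran-6-yl triflate | FC(F)(F)S(=O)(=O)Oc1cc(OC)c2c(c1)O[C@H](c1ccc(OS(C)(=O)=O)cc1)[C@H]2B1Oc2ccccc2O1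
F2 | step 10 | (2S,3S)-4-methoxy-2-(4-mesyloxyphenyl)-3-(4,4,5,5-tetramethyl-1,3,2-dioxaborolan-2-yl)-2,3-dihydrobenzofuran-6-yl triflate | FC(F)(F)S(=O)(=O)Oc1cc(OC)c2c(c1)O[C@H](c1ccc(OS(C)(=O)=O)cc1)[C@H]2B1OC(C)(C)C(C)(C)O1
F3 | step 12 | tetraphenol from 14 (triflate and both mesylates kept) | FC(F)(F)S(=O)(=O)Oc1cc(O)c2c(c1)O[C@H](c1ccc(OS(C)(=O)=O)cc1)[C@H]2c1cc(O)c2c(c1)O[C@H](c1ccc(OS(C)(=O)=O)cc1)[C@H]2c1cc(O)cc(O)c1
F4 | step 12 | tetraacetate of F3 | FC(F)(F)S(=O)(=O)Oc1cc(OC(C)=O)c2c(c1)O[C@H](c1ccc(OS(C)(=O)=O)cc1)[C@H]2c1cc(OC(C)=O)c2c(c1)O[C@H](c1ccc(OS(C)(=O)=O)cc1)[C@H]2c1cc(OC(C)=O)cc(OC(C)=O)c1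
F5 | step 12 | pentaacetate bis-mesylate of the target, E alkene | CC(=O)Oc1ccc(/C=C/c2cc(OC(C)=O)c3c(c2)O[C@H](c2ccc(OS(C)(=O)=O)cc2)[C@H]3c2cc(OC(C)=O)c3c(c2)O[C@H](c2ccc(OS(C)(=O)=O)cc2)[C@H]3c2cc(OC(C)=O)cc(OC(C)=O)c2)cc1
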